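The earlier runs and the new flask were generated by integration with made-up constants.

Saturday's run still held 67.1% of its free monomer at 15.0 min, and that leftover is our way into the next flask.

the same everywhere: free monomer 0.80 M (fed, over 12 min)
- Saturday's: transfer agent 8 mM; initiator 2.7 mol%; run made earlier; the fed solution adds 0.50 times the starting volume
- flask: transfer agent 8.00 mM; initiator 1.8 mol%; the fed solution adds 0.50 times the starting volume; time 2.5 h

Saturday's run (percent of the free monomer charged)

| time / min | monomer in chains / % | free monomer / % |
|---|---|---|
| 3.00 | 0.1 | 24.3 |
| 6.00 | 4.4 | 46.7 |
| 10.0 | 13.9 | 70.1 |
| 12.0 | 20.6 | 79.2 |
| 15.0 | 32.6 | 67.1 |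

(readings scatter by 0.5 percentage points)

- every charge counts on the volume at the start, and the solution that is fed holds the whole dose
- the average divides the monomer in chains by the number of chains begun, living and dead together
- the earlier runs do not show the number of chains; that part of a forecast is a guess
- percentages count the whole charge, also what has not yet gone in
- no earlier run changes the charge of initiator; that part of a forecast is a guess

- whether the average number of monomer units in a chain (chains begun, living or dead) reaches 30 by 2.5 h (yes / no)
- average number of monomer units in a chain (chains begun, living or dead) at 2.5 h

From 12.0 min, when Saturday's feed ended, the free monomer fell at a pseudo-first-order rate of 0.0553 min⁻¹, a mean life of 18.1 min, as a reading.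

We put the times of the new flask on a logarithmic scale, fastest first. The lowest rung is starting chains. In Saturday's run the rate per free monomer was already 0.0407 min⁻¹ between 6.00 min and 10.0 min, against 0.0553 min⁻¹ after the feed, so we place the starting of chains on the scale of the feed, 12 min.

Growth comes next. If growing chains follow the initiator charge, the new flask's life is 27.1 min, 0.354 of a power of ten above the feed. The asked time stands 0.743 higher, which is 5.53 lives, or 2.40 powers of ten down, to 0.398% free monomer. That needs the rate to last, and the readings stop at 15.0 min.

On the top rung we count chains. The loading is on free monomer, so the new flask has 14.4 mM of initiator, more than its 8.00 mM of transfer agent. We guess one chain per initiator and none from the transfer agent. That gives 55.6 units per starter, the free monomer charged over the initiator charged. Once each starter has begun its chain, the average is units per starter times the part reacted: 55.3 at the end, and 30 at 54.0% reacted.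

The forecast gives the same yes but a different average, 96, between 82 and 100, on the words “I assume the mol% is relative to transfer agent”.

The flask answers yes and gives 54.6 units at 2.5 h.

    free monomer + initiator → living end + monomer in chains (k = 0.540 M⁻¹ min⁻¹)
    free monomer + living end → monomer in chains + living end, rate k2*[living end]*[free monomer] (k = 4.40 M⁻¹ min⁻¹)
    living end + transfer agent → dead chain (kL = 1.80 M⁻¹ min⁻¹)

At 2.50 h the living ends, 0.00524 M, and dead chains, 0.00436 M, add up to 9.60 mM, which is the initiator charge spread over the final volume, 9.60 mM. With 1.7% of the free monomer left, units per starter give 54.6. The same number put 30 at 54.0% reacted, and the flask stood at 53.6% reacted when it got there, at 0.479 h.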